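A small charge of free catalyst, 0.0506 % of the starting material in the flask, promised little target in an hour, since cedar read 4.5 % and ash 6.5 % at 60.0 min, so I reckoned the target as a small correction and let the starting material stand as charged.

| setting | cedar | ash | elm | flask |
|---|---|---|---|---|
| starting material | 0.087 M | 0.087 M | 0.13 M | 0.087 M |
| gas phase | 26 mM (held) | 26 mM (held) | 26 mM (held) | 26 mM (held) |
| free catalyst | 29 µM | 66 µM | 44 µM | 44 µM |
| remark | run made earlier | run made earlier | run made earlier |  |
| time |  |  |  | 1.0 h |

| run | time / min | target / % |
|---|---|---|
| cedar | 5.00 | 0 |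
| cedar | 8.00 | 0.5 |
| cedar | 12.0 | 0.6 |
| cedar | 15.0 | 1.8 |
| cedar | 25.0 | 2.1 |
| cedar | 40.0 | 3.6 |
| cedar | 60.0 | 4.5 |
| ash | 5.00 | 1.0 |
| ash | 8.00 | 1.2 |
| ash | 12.0 | 1.3 |
| ash | 15.0 | 1.7 |
| ash | 25.0 | 3.4 |
| ash | 40.0 | 4.6 |
| ash | 60.0 | 6.5 |
| elm | 5.00 | 0.2 |
| elm | 15.0 | 1.3 |
| elm | 30.0 | 3.1 |
| elm | 40.0 | 4.2 |
| elm | 60.0 | 5.1 |

(each reading ± 0.3 percentage points)

- at the start none of the gas is dissolved
- candidate steps: gas phase <-> dissolved gas; starting material + dissolved gas + free catalyst -> free catalyst + target; dissolved gas + free catalyst <-> idle complex; 2 free catalyst -> spent catalyst; target + free catalyst <-> isomer of the product + free catalyst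

- Wednesday's: doubling the transfer coefficient of the gas phase, all else as stated
- Monday's: doubling the amount of free catalyst, all else as stated
- Sunday's: doubling the saturation concentration of gas phase, all else as stated

- target at 1.0 h, in percent of the starting material charged
- the change that raises the amount of target at 1.0 h, in percent of the starting material charged most ("none" if none brings more than 2 percentage points) (Wednesday's / Monday's / Sunday's / none)
- amount of target at 1.0 h, in percent of the starting material charged, after Sunday's

Those two last readings gave me an apparent catalyst order of 0.447 and, at the flask's charge, 5.42 %. Elm, with the flask's catalyst charge and more starting material, read 5.1 % at 60.0 min, a percentage close to that figure, so I took the rate as pseudo-first-order in starting material. The rule I carried was the mean slope, the fraction of the charge turned into target per minute from time zero: 9.04 × 10⁻⁴ min⁻¹. Elm's readings drew the curve around that line. Elm read 0.2 % at 5.00 min where the line gave 0.452 %, each reading carrying a scatter of 0.3 percentage points. Between its readings at 15.0 min and 40.0 min elm's slope read 0.00116 min⁻¹, and up to its last reading 4.50 × 10⁻⁴ min⁻¹, so elm was still rising when its readings stopped. Scaling the slope, I expected Monday's to add 2 points. Supposing the slope followed the saturation concentration, which no run varied, Sunday's would give 10.8 %, a larger gain. For Wednesday's I had no slope to scale.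

The forecast said 5.3 % of target, Sunday's as the best change and 9 % after Sunday's, holding that “Doubling the gas should nearly double the rate”.

The flask gave 5.70 %, a mean slope of 9.49 × 10⁻⁴ min⁻¹; Sunday's was best, at 9.75 %.

    gas phase ⇌ dissolved gas, rate k1*(csat - [dissolved gas]) (kL = 0.0610 min⁻¹)
    starting material + dissolved gas + free catalyst → free catalyst + target (k = 7300 M⁻² min⁻¹)
    dissolved gas + free catalyst ⇌ idle complex, settled at all times (K = 61.0 M⁻¹)
    2 free catalyst → spent catalyst (k = 1400 M⁻¹ min⁻¹)
    target + free catalyst ⇌ isomer of the product + free catalyst, rate k5*[free catalyst]*[target] forward; the back reaction follows from the equilibrium constant (K = 0.470, k = 1100 M⁻¹ min⁻¹)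

The flask had not come to rest at 1.0 h. At 10.0 h target stood at 19.9 %, less than the 54.2 % of the line, with 72.6 % of the starting material still there and free catalyst down from 13.8 % to 2.95 % of its charge. The mean slope over those later hours was 2.64 × 10⁻⁴ min⁻¹, and isomer of the product had reached 7.42 %.

For the same flask read at 15 min, the mean slope gave 1.36 %; the computed target there was 1.43 %.

(The readings were generated by integration from invented constants; the scatter is artificial.)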